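**Retrosynthetic overview**

1. The route rests on one feature of the ring A / ring C fusion: O1 (on C8a) and the C4 carbonyl (on C4a) are ortho to each other, and the C5 methoxy group sits beside C4a. This is the pattern in which an oxygen nucleophile and then an acyl group add across C1≡C2 of 3,5-dimethoxybenzyne.
2. Key disconnection, both bonds in one operation: O1–C8a and C4–C4a. This gives an ortho-silylaryl triflate as aryne precursor and the C2–C3–C4 piece, a (3S)-3-aryl-3-hydroxypropanoate that already carries ring B and the stereocentre.
3. The hydroxy ester enters the annulation as its trimethylsilyl ether. A free O–H would quench the aryl anion, so the alkoxide is released only by fluoride, and silicon also takes up the methoxide that is expelled.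
4. Aryne precursor: carbamate-directed ortho-silylation of 3,5-dimethoxyphenol, then carbamate-to-triflate exchange (steps 1–3). Hydroxy ester: Claisen carboxylation of 2',3',4'-trimethoxyacetophenone, asymmetric hydrogenation that sets C2, O-silylation (steps 4–6).
5. Ring order: rings A and B are bought; the pyranone ring C is the only ring formed, last, in step 7, which gives the target directly.

Key step: step 7

**Route**

Step 1
Reactants: 1 3,5-dimethoxyphenol
Product: 2 3,5-dimethoxyphenyl N-isopropylcarbamate
Conditions: i-PrNCO, Et3N (cat.), CH2Cl2, 23 °C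
Reagents that add atoms: isopropyl isocyanate, CC(C)N=C=O
Why: Amine-catalysed addition of the phenol to the isocyanate (carbamoylation) is a clean addition and installs an N–H carbamate that directs ortho-metalation after N-silylation and can later be removed under mild base.

Step 2
Reactants: 2 3,5-dimethoxyphenyl N-isopropylcarbamate
Product: 6 3,5-dimethoxy-2-(trimethylsilyl)phenyl N-isopropylcarbamate, via N-silyl carbamate 3 (not isolated), via ortho-lithiated carbamate 4 (not isolated), via bis-silyl carbamate 5 (not isolated)
Conditions: TBSOTf, TMEDA, Et2O, 0 to 23 °C; n-BuLi (2 equiv), TMEDA, −78 °C; TMSCl, −78 to 23 °C; aq NaHSO4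
Reagents that add atoms: chlorotrimethylsilane, C[Si](C)(C)Cl, in the product 6; in the intermediates 3 to 5 only: tert-butyldimethylsilyl triflate, CC(C)(C)[Si](C)(C)OS(=O)(=O)C(F)(F)F, and n-butyllithium, [Li]CCCC
Why: Directed ortho-metalation of the N-silylated carbamate should occur at C2, where the carbamate and the C3 methoxy group cooperate, rather than at C4 between the two methoxy groups; −78 °C holds back the anionic Fries shift, the aryllithium is trapped by TMSCl, and the N-silyl group falls off on acidic work-up.

Step 3
Reactants: 6 3,5-dimethoxy-2-(trimethylsilyl)phenyl N-isopropylcarbamate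
Product: 8 3,5-dimethoxy-2-(trimethylsilyl)phenyl trifluoromethanesulfonate, via silylphenol 7 (not isolated)
Conditions: DBU, Et2NH, MeCN, 40 °C; then PhNTf2, 23 °C
Reagents that add atoms: N-phenylbis(trifluoromethanesulfonimide), O=S(=O)(N(c1ccccc1)S(=O)(=O)C(F)(F)F)C(F)(F)F
Why: DBU deprotonates the N–H carbamate, which fragments (E1cB) to the phenoxide and isopropyl isocyanate that diethylamine scavenges as a urea, and the phenoxide is O-sulfonylated in the same flask by the mild triflyl donor PhNTf2, which spares the aryl–silicon bond.

Step 4
Reactants: 9 2',3',4'-trimethoxyacetophenone; 10 dimethyl carbonate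
Product: 11 methyl 3-oxo-3-(2,3,4-trimethoxyphenyl)propanoate
Conditions: NaH, toluene, reflux; aq HCl, 0 °C
Reagents that add atoms: none
Why: Crossed Claisen condensation (C-acylation of the ketone enolate by the non-enolisable carbonate) is driven to completion by deprotonation of the β-keto ester as it forms.

Step 5
Reactants: 11 methyl 3-oxo-3-(2,3,4-trimethoxyphenyl)propanoate
Product: 12 methyl (3S)-3-hydroxy-3-(2,3,4-trimethoxyphenyl)propanoate
Conditions: H2 (50 atm), RuCl2[(R)-BINAP] (cat.), MeOH, 50 °C
Reagents that add atoms: none
Why: Noyori asymmetric hydrogenation of a β-keto ester: the ester carbonyl chelates ruthenium and the (R)-BINAP ligand delivers hydride to the ketone face that gives the 3S alcohol (the same spatial sense that gives (R)-3-hydroxybutanoate from acetoacetate; the descriptor differs only because aryl outranks CH2CO2Me).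

Step 6
Reactants: 12 methyl (3S)-3-hydroxy-3-(2,3,4-trimethoxyphenyl)propanoate
Product: 13 methyl (3S)-3-(trimethylsilyloxy)-3-(2,3,4-trimethoxyphenyl)propanoate
Conditions: TMSCl, imidazole, CH2Cl2, 0 °C; filtration, no aqueous work-up
Reagents that add atoms: chlorotrimethylsilane, C[Si](C)(C)Cl
Why: Standard O-silylation of a secondary alcohol with a silyl chloride and imidazole leaves the stereocentre untouched and turns the alcohol into a latent alkoxide that fluoride or another alkoxide can unmask.

Step 7
Reactants: 8 3,5-dimethoxy-2-(trimethylsilyl)phenyl trifluoromethanesulfonate; 13 methyl (3S)-3-(trimethylsilyloxy)-3-(2,3,4-trimethoxyphenyl)propanoate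
Product: 17 (2S)-5,7-dimethoxy-2-(2,3,4-trimethoxyphenyl)chroman-4-one, via 3,5-dimethoxybenzyne 14 (not isolated), via alkoxide 15 (not isolated), via aryl anion 16 (not isolated)
Conditions: 8 (1.5 equiv), [Bu4N][Ph3SiF2] (TBAT, 1.2 equiv, in portions), THF, 0 to 23 °C; pH 7 phosphate buffer
Reagents that add atoms: none
Why: Proposed new method: fluoride from TBAT strips the C-silyl group of 8 (loss of triflate gives aryne 14) and the O-silyl group of 13 (alkoxide 15); 15 adds to the aryne carbon remote from the C3 methoxy group to form O1–C8a, and aryl anion 16, held next to that methoxy group, attacks the ester carbonyl in a 6-exo-trig acyl substitution that forms C4–C4a, closes the pyranone ring and expels methoxide. The closest known reaction type is the fluoride-induced annulation of arynes with methyl salicylates to xanthones (O-arylation, then acyl capture); new is an aliphatic, enolisable, stereogenic alkoxide in place of a phenoxide. No stereocentre is formed: the benzylic C–O bond is never broken, so 3S in 13 becomes 2S in 17. The needed regioselectivity, oxygen at C8a and acyl at C4a beside the C5 methoxy group, is secured by the C3 methoxy group of the aryne, whose inductive effect and distortion of the triple bond direct nucleophiles to the far carbon. The silyl ether is used because a free O–H would quench 16 to the open aryl ether, THF because it is not a C–H acid, and the alpha-methylene can reach the anion only through a bent transition state that should lose to carbonyl addition. Methoxide is taken up by silicon of 13 or 8 (giving MeOSiMe3 and a new alkoxide or aryne), and with TBAT in deficit to 8 all basic anions end as silanes and triflate, so the base-labile product is not left to enolise, ring-open to the chalcone and racemise.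

**Compound list**

1 | 3,5-dimethoxyphenol | COc1cc(O)cc(OC)c1 | starting material
2 | 3,5-dimethoxyphenyl N-isopropylcarbamate | COc1cc(OC)cc(OC(=O)NC(C)C)c1 | intermediate
3 | 3,5-dimethoxyphenyl N-(tert-butyldimethylsilyl)-N-isopropylcarbamate (formed in the flask, not isolated) | COc1cc(OC)cc(OC(=O)N(C(C)C)[Si](C)(C)C(C)(C)C)c1 | intermediate
4 | 2-lithio-3,5-dimethoxyphenyl N-(tert-butyldimethylsilyl)-N-isopropylcarbamate (formed in the flask, not isolated) | [Li]c1c(OC)cc(OC)cc1OC(=O)N(C(C)C)[Si](C)(C)C(C)(C)C | intermediate
5 | 3,5-dimethoxy-2-(trimethylsilyl)phenyl N-(tert-butyldimethylsilyl)-N-isopropylcarbamate (formed in the flask, not isolated) | COc1cc(OC)c([Si](C)(C)C)c(OC(=O)N(C(C)C)[Si](C)(C)C(C)(C)C)c1 | intermediate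
6 | 3,5-dimethoxy-2-(trimethylsilyl)phenyl N-isopropylcarbamate | COc1cc(OC)c([Si](C)(C)C)c(OC(=O)NC(C)C)c1 | intermediate
7 | 3,5-dimethoxy-2-(trimethylsilyl)phenol (formed in the flask as its DBU salt, not isolated) | COc1cc(OC)c([Si](C)(C)C)c(O)c1 | intermediate
8 | 3,5-dimethoxy-2-(trimethylsilyl)phenyl trifluoromethanesulfonate | COc1cc(OC)c([Si](C)(C)C)c(OS(=O)(=O)C(F)(F)F)c1 | intermediate
9 | 2',3',4'-trimethoxyacetophenone | CC(=O)c1ccc(OC)c(OC)c1OC | starting material
10 | dimethyl carbonate | COC(=O)OC | starting material
11 | methyl 3-oxo-3-(2,3,4-trimethoxyphenyl)propanoate | COC(=O)CC(=O)c1ccc(OC)c(OC)c1OC | intermediate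
12 | methyl (3S)-3-hydroxy-3-(2,3,4-trimethoxyphenyl)propanoate | COC(=O)C[C@H](O)c1ccc(OC)c(OC)c1OC | intermediate
13 | methyl (3S)-3-(trimethylsilyloxy)-3-(2,3,4-trimethoxyphenyl)propanoate | COC(=O)C[C@H](O[Si](C)(C)C)c1ccc(OC)c(OC)c1OC | intermediate
14 | 3,5-dimethoxybenzyne, 1,2-didehydro-3,5-dimethoxybenzene (formed in the flask, not isolated) | COC1=CC(OC)=CC#C1 | intermediate
15 | (1S)-3-methoxy-3-oxo-1-(2,3,4-trimethoxyphenyl)propan-1-olate, tetrabutylammonium as counter-ion (formed in the flask, not isolated) | COC(=O)C[C@H]([O-])c1ccc(OC)c(OC)c1OC | intermediate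
16 | aryl anion of methyl (3S)-3-(3,5-dimethoxyphenoxy)-3-(2,3,4-trimethoxyphenyl)propanoate, charge on the phenoxy-ring carbon between the ether oxygen and a methoxy group, tetrabutylammonium as counter-ion (formed in the flask, not isolated) | COC(=O)C[C@H](Oc1cc(OC)cc(OC)[c-]1)c1ccc(OC)c(OC)c1OC | intermediate
17 | (2S)-5,7-dimethoxy-2-(2,3,4-trimethoxyphenyl)chroman-4-one | COc1cc(OC)c2c(c1)O[C@H](c1ccc(OC)c(OC)c1OC)CC2=O | target

**Step count**

Total steps: 7. Longest linear sequence: 4 steps (1, 2, 3, 7 or 4, 5, 6, 7).

**Steps most likely to fail**

Step 7 (proposed new method). Several processes could divert it: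
- proton transfer from the alpha-methylene to the aryl anion, followed by β-elimination of the aryloxide;
- retro-aldol fragmentation of the free alkoxide;
- attack of the alkoxide at the sulfur of the triflate;
- base-induced enolisation of the product with ring opening and loss of configuration.

The fallback makes the same ring by known reactions, one bond at a time, setting out from keto ester 11 and phenol 1 and coming back at target 17. Hydrogenation of 11 as in step 5 but with RuCl2[(S)-BINAP] would give methyl (3R)-3-hydroxy-3-(2,3,4-trimethoxyphenyl)propanoate F1. Mitsunobu etherification of F1 with 1 (PPh3, DIAD, toluene, 0 °C) should form the O1–C2 bond with inversion and give methyl (3S)-3-(3,5-dimethoxyphenoxy)-3-(2,3,4-trimethoxyphenyl)propanoate F2. Saponification (LiOH, THF/H2O, 0 °C) would give (3S)-3-(3,5-dimethoxyphenoxy)-3-(2,3,4-trimethoxyphenyl)propanoic acid F3. Intramolecular Friedel–Crafts acylation through the mixed trifluoroacetic anhydride (TFAA, CH2Cl2, 0 °C) should then close C4–C4a onto the activated ring; both ortho positions are equivalent, so only the 5,7-dimethoxy pattern of 17 can result.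

Step 2. Lithiation could go to C4 between the two methoxy groups, or the carbamoyl group could migrate to carbon (anionic Fries shift) before silylation. The fallback places silicon by halogen–metal exchange instead, setting out from phenol 1 and coming back at triflate 8. Bromination (NBS, CH2Cl2, −78 °C) would give 2-bromo-3,5-dimethoxyphenol F4, to be separated from its 4-bromo isomer. O-Silylation (HMDS, THF, reflux) would give (2-bromo-3,5-dimethoxyphenoxy)trimethylsilane F5. n-BuLi (THF, −78 °C) should effect bromine–lithium exchange and a 1,3 O-to-C silyl shift (retro-Brook) to lithium 3,5-dimethoxy-2-(trimethylsilyl)phenoxide F6, which Tf2O would convert in the same flask into 8.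

Step 5. The ortho-methoxy group could erode facial discrimination in the chelate, and the electron-rich benzylic alcohol could solvolyse in warm methanol. The fallback is a resolution, setting out from keto ester 11 and coming back at hydroxy ester 12. NaBH4 (MeOH, 0 °C) would give racemic methyl 3-hydroxy-3-(2,3,4-trimethoxyphenyl)propanoate F7. Kinetic resolution by acylation with vinyl acetate and the lipase of Burkholderia cepacia (an enzyme; t-BuOMe, 30 °C) is expected, from the empirical rule for secondary alcohols with aryl as the large group, to acylate the 3R enantiomer to methyl (3R)-3-acetoxy-3-(2,3,4-trimethoxyphenyl)propanoate F8 and leave 12, which is separated by chromatography.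

**Further compounds**

F1 | step 7 | methyl (3R)-3-hydroxy-3-(2,3,4-trimethoxyphenyl)propanoate | COC(=O)C[C@@H](O)c1ccc(OC)c(OC)c1OC
F2 | step 7 | methyl (3S)-3-(3,5-dimethoxyphenoxy)-3-(2,3,4-trimethoxyphenyl)propanoate | COC(=O)C[C@H](Oc1cc(OC)cc(OC)c1)c1ccc(OC)c(OC)c1OC
F3 | step 7 | (3S)-3-(3,5-dimethoxyphenoxy)-3-(2,3,4-trimethoxyphenyl)propanoic acid | OC(=O)C[C@H](Oc1cc(OC)cc(OC)c1)c1ccc(OC)c(OC)c1OC
F4 | step 2 | 2-bromo-3,5-dimethoxyphenol | COc1cc(O)c(Br)c(OC)c1
F5 | step 2 | (2-bromo-3,5-dimethoxyphenoxy)trimethylsilane | COc1cc(O[Si](C)(C)C)c(Br)c(OC)c1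
F6 | step 2 | lithium 3,5-dimethoxy-2-(trimethylsilyl)phenoxide | [Li+].COc1cc([O-])c([Si](C)(C)C)c(OC)c1
F7 | step 5 | racemic methyl 3-hydroxy-3-(2,3,4-trimethoxyphenyl)propanoate | COC(=O)CC(O)c1ccc(OC)c(OC)c1OC
F8 | step 5 | methyl (3R)-3-acetoxy-3-(2,3,4-trimethoxyphenyl)propanoate | COC(=O)C[C@@H](OC(C)=O)c1ccc(OC)c(OC)c1OC
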